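**Plan**

1. Retrosynthesis: the lactone carbonyl C-1 and the ketone C-6 are 1,6-related and O-10 is δ to C-6, so they are joined to a C-1=C-6 enol ether. The ten-membered keto-lactone is then the ozonolysis product of a 2-methylhexahydrochromene. The next cuts are the exocyclic enol-ether C=C (lactone-enolate Claisen addition, then dehydration), C-2–C-3 (aldol) and C-4–C-5 (Michael) of the temporary cyclohexane.
2. Western part, forward: (R)-propylene oxide → α-methylene ketone; an amine-catalysed Michael/aldol annulation closes the carbocycle at C-2–C-3; anti borylation/oxidation oxygenates C-3; acid closes the pyran enol ether and the trans γ-lactone.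
3. Eastern part, forward: 2-acetyl-5-methylfuran → β-keto ester → transfer hydrogenation → Achmatowicz rearrangement (furan dearomatised to the pyranone) → silane reduction → hydrogenation → hydride reduction/lactonisation to the cis-furo[3,2-b]pyranone.
4. Union and end game: the γ-lactone enolate of the tricycle (ketone and macrolactone still masked as the enol ether) adds to the bicyclic lactone; dehydration gives the E vinylogous carbonate; ozonolysis of C-1=C-6 releases the decanolide last.
5. Stereochemistry: C-9 from (R)-propylene oxide; C-4 from the prolinol-ether catalyst; C-3 from anti addition of boron relative to C-4; the pyran carbinol centre from the Ru–TsDPEN transfer hydrogenation, its 2,6-cis methyl and cis ring fusion by substrate control; alkene geometry by thermodynamic control.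

Key step: step 4

Numbering: locants C-1 to O-10 in the text are those of the ten-membered lactone of the target (C-1 lactone carbonyl, C-2 CH2, C-3 CH–O, C-4 CH, C-5 CH2, C-6 ketone, C-7, C-8, C-9 CHMe, O-10). Compound names keep their own systematic locants.

Assumption: the E geometry of the exocyclic enol ether (lactone carbonyl anti to the tetrahydrofuran oxygen) is taken to be the thermodynamically preferred one, as is usual for ester-conjugated 2-alkylidenetetrahydrofurans.

**Route**

Step 1
Reactants: 1 (R)-propylene oxide; 2 2-(2-bromoethyl)-2-methyl-1,3-dioxolane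
Product: 5 (6R)-6-hydroxyheptan-2-one, via Grignard reagent 3 (not isolated), via ketal alcohol 4 (not isolated)
Conditions: Mg, THF, 25 °C; CuI (10 mol%), 1, −30 → 0 °C; then 2 M HCl, THF, rt
Reagents that add atoms: water, O (ketone oxygen of 5); magnesium, [Mg] (in intermediate 3 only)
Why: Copper-catalysed Grignard opening of the terminal epoxide at its CH2 carbon (SN2) should form the C-7–C-8 bond without touching the (R)-carbinol, and aqueous acid then hydrolyses the dioxolane, so C-9 comes from the chiral pool.

Step 2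
Reactants: 5 (6R)-6-hydroxyheptan-2-one
Product: 6 (6R)-6-[(tert-butyldimethylsilyl)oxy]heptan-2-one
Conditions: TBSCl, imidazole, DMF, rt
Reagents that add atoms: tert-butyldimethylsilyl chloride, CC(C)(C)[Si](C)(C)Cl
Why: Standard silyl ether formation protects O-10 so that the hydroxyl cannot add to the enone made in step 3 by oxa-Michael cyclisation.

Step 3
Reactants: 6 (6R)-6-[(tert-butyldimethylsilyl)oxy]heptan-2-one
Product: 7 (6R)-6-[(tert-butyldimethylsilyl)oxy]-3-methylideneheptan-2-one
Conditions: (CH2O)n, iPr2NH2+ CF3CO2− (1 equiv), CF3CO2H (10 mol%), THF, reflux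
Reagents that add atoms: paraformaldehyde (as formaldehyde), C=O
Why: Mannich-type α-methylenation: acid-mediated enolisation of the methyl alkyl ketone toward the more substituted α-carbon, aminomethylation and β-elimination of the amine should give the 1,1-disubstituted enone, whose CH2 becomes C-5.

Step 4
Reactants: 7 (6R)-6-[(tert-butyldimethylsilyl)oxy]-3-methylideneheptan-2-one; 8 methyl 4-oxobutanoate
Product: 11 methyl 2-[(1R)-4-oxo-5-{(3R)-3-[(tert-butyldimethylsilyl)oxy]butyl}cyclohex-2-en-1-yl]acetate (both C-5 epimers), via Michael adduct 9 (not isolated), via ketol 10 (not isolated)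
Conditions: (R)-2-(methoxydiphenylmethyl)pyrrolidine (10 mol%), ethyl 3,4-dihydroxybenzoate (20 mol%), 8 (1.5 equiv), neat, 4 °C; then MeOH, NaOMe (0.6 equiv), 0 → 25 °C
Reagents that add atoms: none
Why: The prolinol-ether catalyst converts aldehyde 8 into its E-enamine, which adds through the future C-4 to the unsubstituted terminus (future C-5) of enone 7; hydrolysis releases keto-aldehyde 9, and methoxide then enolises its methyl ketone toward the CH3 group (future C-2), which attacks the C-3 aldehyde and, after E1cB loss of water from ketol 10, gives enone 11. The closest known reaction type is the amine-catalysed Michael addition of aldehydes to vinyl ketones followed by base-induced aldol condensation, that is, an enantioselective Robinson-type annulation. The one ring that closes does so by the C-2–C-3 bond in a 6-(enolendo)-exo-trig aldol step, and it is six-membered only because the C-1–C-6 bond of 7, which the target does not contain, holds the future lactone carbonyl carbon next to the future ketone carbon, so this bond of the ten-membered ring is made without any medium-ring penalty. The one lasting stereocentre, C-4, should be set as R by the catalyst, whose diphenyl(methoxy)methyl group shields one face of the enamine; C-6 forms unselectively and is erased in step 6, and C-3 is sp2 in 11 and is oxygenated in step 5. The step needs conjugate addition to outrun self-aldolisation of 8 (excess 8, neat, low temperature), aldolisation from the methyl side only (the C-6-side and aldehyde enolates could close only four-membered rings, and the ester is not enolised by methoxide) and retention of the C-4 configuration (ring closure is faster than enolisation of the α-branched aldehyde; MeOH makes ester exchange degenerate and leaves the silyl ether intact).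

Step 5
Reactants: 11 methyl 2-[(1R)-4-oxo-5-{(3R)-3-[(tert-butyldimethylsilyl)oxy]butyl}cyclohex-2-en-1-yl]acetate
Product: 13 methyl 2-[(1R,2S)-2-hydroxy-4-oxo-5-{(3R)-3-[(tert-butyldimethylsilyl)oxy]butyl}cyclohexyl]acetate (both C-5 epimers), via boronate 12 (not isolated)
Conditions: B2pin2, CuCl (5 mol%), NaOtBu (10 mol%), DPEphos (5 mol%), MeOH (2 equiv), THF, rt; then NaBO3·4H2O, THF/H2O, 0 °C
Reagents that add atoms: sodium perborate, [Na+].[Na+].O[B-]1(O)OO[B-](O)(O)OO1 (hydroxyl oxygen); bis(pinacolato)diboron, CC1(C)OB(OC1(C)C)B1OC(C)(C)C(C)(C)O1 (boron of intermediate 12 only)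
Why: Copper-catalysed conjugate borylation should deliver boron to C-3 anti to the adjacent C-4 substituent of the cyclohexenone, and perborate oxidation of the C–B bond proceeds with retention, which sets the 3,4-trans (3S) carbinol as a β-hydroxy ketone under conditions too mild for elimination.

Step 6
Reactants: 13 methyl 2-[(1R,2S)-2-hydroxy-4-oxo-5-{(3R)-3-[(tert-butyldimethylsilyl)oxy]butyl}cyclohexyl]acetate
Product: 15 (3aR,7R,9aS)-7-methyl-3,3a,4,5,6,7,9,9a-octahydro-2H-furo[3,2-g]chromen-2-one, via methyl ketal 14 (not isolated)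
Conditions: CSA (10 mol%), MeOH, rt; evaporate; PPTS (20 mol%), PhMe, 5 Å MS, 90 °C
Reagents that add atoms: methanol, CO (methoxy group of intermediate 14 only)
Why: Acidic methanol removes the silyl group and the δ-hydroxy ketone closes to the cyclic methyl ketal; on heating with PPTS, loss of MeOH toward the more substituted side should give the tetrasubstituted C-1=C-6 enol ether (erasing the epimeric centre) while the trans hydroxyl and ester close to the γ-lactone (ketalisation/elimination and lactonisation), the sieves removing MeOH.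

Step 7
Reactants: 16 2-acetyl-5-methylfuran
Product: 17 ethyl 3-(5-methylfuran-2-yl)-3-oxopropanoate
Conditions: NaH, (EtO)2CO, THF, reflux; AcOH quench
Reagents that add atoms: diethyl carbonate, CCOC(=O)OCC
Why: Crossed Claisen condensation of the methyl ketone enolate with non-enolisable diethyl carbonate, driven by deprotonation of the β-keto ester product.

Step 8
Reactants: 17 ethyl 3-(5-methylfuran-2-yl)-3-oxopropanoate
Product: 18 ethyl (3S)-3-hydroxy-3-(5-methylfuran-2-yl)propanoate
Conditions: RuCl(p-cymene)[(S,S)-TsDPEN] (1 mol%), HCO2H/Et3N (5:2), 30 °C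
Reagents that add atoms: none
Why: Noyori-type asymmetric transfer hydrogenation of a heteroaryl ketone, in which the CH–π contact between the arene ligand and the furan fixes the hydride transfer face; it should give the (S)-carbinol that becomes the pyran C–O stereocentre.

Step 9
Reactants: 18 ethyl (3S)-3-hydroxy-3-(5-methylfuran-2-yl)propanoate
Product: 19 ethyl 2-[(2S)-6-hydroxy-6-methyl-3-oxo-3,6-dihydro-2H-pyran-2-yl]acetate (anomer mixture)
Conditions: NBS, NaHCO3, NaOAc, THF/H2O (4:1), 0 °C
Reagents that add atoms: water, O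
Why: Achmatowicz rearrangement: bromonium-induced oxidative dearomatisation of the furan gives a cis-enedione, which recloses through the carbinol oxygen to the 6-hydroxypyran-3-one with the carbinol centre unchanged.

Step 10
Reactants: 19 ethyl 2-[(2S)-6-hydroxy-6-methyl-3-oxo-3,6-dihydro-2H-pyran-2-yl]acetate
Product: 20 ethyl 2-[(2S,6R)-6-methyl-3-oxo-3,6-dihydro-2H-pyran-2-yl]acetate
Conditions: Et3SiH, CF3CO2H, CH2Cl2, −40 → −10 °C
Reagents that add atoms: none
Why: Ionic (Kishi-type) reduction: acid ionises the hemiketal to the conjugated oxocarbenium ion and the silane adds pseudo-axially on the face that leaves both ring substituents pseudo-equatorial, which should give the 2,6-cis ether.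

Step 11
Reactants: 20 ethyl 2-[(2S,6R)-6-methyl-3-oxo-3,6-dihydro-2H-pyran-2-yl]acetate
Product: 21 ethyl 2-[(2S,6R)-6-methyl-3-oxooxan-2-yl]acetate
Conditions: H2 (1 atm), Pd/C, EtOAc, rt
Reagents that add atoms: none
Why: Heterogeneous hydrogenation of the enone C=C; the ketone, the ester and both stereocentres are not affected.

Step 12
Reactants: 21 ethyl 2-[(2S,6R)-6-methyl-3-oxooxan-2-yl]acetate
Product: 23 (3aS,5R,7aS)-5-methylhexahydro-2H-furo[3,2-b]pyran-2-one, via hydroxy ester 22 (not isolated)
Conditions: LiBH(sBu)3, THF, −78 °C; aq NH4Cl; then TsOH·H2O (cat.), CH2Cl2, rt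
Reagents that add atoms: none
Why: Substrate-controlled ketone reduction: the bulky hydride attacks the 2,6-diequatorial oxan-3-one from the equatorial direction to give the axial 3-hydroxyl cis to the C-2 side chain, and this cis γ-hydroxy ester should close to the cis-fused γ-lactone on acid treatment.

Step 13
Reactants: 15 (3aR,7R,9aS)-7-methyl-3,3a,4,5,6,7,9,9a-octahydro-2H-furo[3,2-g]chromen-2-one; 23 (3aS,5R,7aS)-5-methylhexahydro-2H-furo[3,2-b]pyran-2-one
Product: 26 (3E,3aR,7R,9aS)-7-methyl-3-[(3aS,5R,7aS)-5-methylhexahydro-2H-furo[3,2-b]pyran-2-ylidene]-3,3a,4,5,6,7,9,9a-octahydro-2H-furo[3,2-g]chromen-2-one, via lithium enolate 24 (not isolated), via lactol 25 (not isolated)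
Conditions: LiN(SiMe3)2, THF, −78 °C; then 23, −78 → −40 °C; AcOH, −78 °C; crude, PPTS (20 mol%), PhMe, 5 Å MS, 70 °C
Reagents that add atoms: lithium bis(trimethylsilyl)amide, [Li]N([Si](C)(C)C)[Si](C)(C)C (lithium of intermediate 24 only)
Why: Crossed Claisen-type addition of the γ-lactone enolate (the only enolisable position of 15, because the ketone and the macrolactone are masked as the enol ether) to the lactone carbonyl of 23 gives the cyclic hemiketal of the β-keto lactone, and acid-catalysed dehydration under equilibrating conditions should give the conjugated exocyclic enol ether as the more stable E isomer.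

Step 14
Reactants: 26 (3E,3aR,7R,9aS)-7-methyl-3-[(3aS,5R,7aS)-5-methylhexahydro-2H-furo[3,2-b]pyran-2-ylidene]-3,3a,4,5,6,7,9,9a-octahydro-2H-furo[3,2-g]chromen-2-one
Product: 27 Cordycicadin D
Conditions: O3 (1.0 equiv, Sudan Red 7B end point), CH2Cl2/MeOH (5:1), NaHCO3, −78 °C; then Me2S, −78 °C → rt
Reagents that add atoms: ozone, [O-][O+]=O
Why: Ozonolysis of an enol ether: the electron-rich tetrasubstituted C-1=C-6 bond should react far faster with electrophilic ozone than the ester-conjugated push–pull enol ether, so titration to the dye end point and reductive work-up cleave only the former, turning C-1 into the lactone carbonyl and C-6 into the ketone and opening the bicycle to the ten-membered ring.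

**Compound list**

1 | (R)-propylene oxide [(2R)-2-methyloxirane] | C[C@@H]1CO1 | starting material
2 | 2-(2-bromoethyl)-2-methyl-1,3-dioxolane | CC1(CCBr)OCCO1 | starting material
3 | [2-(2-methyl-1,3-dioxolan-2-yl)ethyl]magnesium bromide | CC1(CC[Mg]Br)OCCO1 | intermediate (not isolated)
4 | (2R)-5-(2-methyl-1,3-dioxolan-2-yl)pentan-2-ol | C[C@@H](O)CCCC1(C)OCCO1 | intermediate (not isolated)
5 | (6R)-6-hydroxyheptan-2-one | C[C@@H](O)CCCC(C)=O | intermediate
6 | (6R)-6-[(tert-butyldimethylsilyl)oxy]heptan-2-one | CC(=O)CCC[C@@H](C)O[Si](C)(C)C(C)(C)C | intermediate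
7 | (6R)-6-[(tert-butyldimethylsilyl)oxy]-3-methylideneheptan-2-one | CC(=O)C(=C)CC[C@@H](C)O[Si](C)(C)C(C)(C)C | intermediate
8 | methyl 4-oxobutanoate | COC(=O)CCC=O | starting material
9 | methyl (3R,8R)-5-acetyl-8-[(tert-butyldimethylsilyl)oxy]-3-formylnonanoate (both C-5 epimers) | COC(=O)C[C@H](C=O)CC(CC[C@@H](C)O[Si](C)(C)C(C)(C)C)C(C)=O | intermediate (not isolated)
10 | methyl 2-[(1R)-2-hydroxy-4-oxo-5-{(3R)-3-[(tert-butyldimethylsilyl)oxy]butyl}cyclohexyl]acetate (ketol, mixture at C-2 and C-5) | COC(=O)C[C@@H]1C(O)CC(=O)C(CC[C@@H](C)O[Si](C)(C)C(C)(C)C)C1 | intermediate (not isolated)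
11 | methyl 2-[(1R)-4-oxo-5-{(3R)-3-[(tert-butyldimethylsilyl)oxy]butyl}cyclohex-2-en-1-yl]acetate (both C-5 epimers) | COC(=O)C[C@@H]1C=CC(=O)C(CC[C@@H](C)O[Si](C)(C)C(C)(C)C)C1 | intermediate
12 | methyl 2-[(1R,2S)-4-oxo-2-(4,4,5,5-tetramethyl-1,3,2-dioxaborolan-2-yl)-5-{(3R)-3-[(tert-butyldimethylsilyl)oxy]butyl}cyclohexyl]acetate | COC(=O)C[C@@H]1[C@@H](B2OC(C)(C)C(C)(C)O2)CC(=O)C(CC[C@@H](C)O[Si](C)(C)C(C)(C)C)C1 | intermediate (not isolated)
13 | methyl 2-[(1R,2S)-2-hydroxy-4-oxo-5-{(3R)-3-[(tert-butyldimethylsilyl)oxy]butyl}cyclohexyl]acetate (both C-5 epimers) | COC(=O)C[C@@H]1[C@@H](O)CC(=O)C(CC[C@@H](C)O[Si](C)(C)C(C)(C)C)C1 | intermediate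
14 | methyl 2-[(2R,6R,7S)-7-hydroxy-8a-methoxy-2-methyloctahydro-2H-chromen-6-yl]acetate (mixture at C-4a and C-8a) | COC(=O)C[C@@H]1[C@@H](O)CC2(OC)O[C@H](C)CCC2C1 | intermediate (not isolated)
15 | (3aR,7R,9aS)-7-methyl-3,3a,4,5,6,7,9,9a-octahydro-2H-furo[3,2-g]chromen-2-one | C[C@@H]1CCC2=C(O1)C[C@@H]3OC(=O)C[C@H]3C2 | intermediate
16 | 2-acetyl-5-methylfuran | CC(=O)c1ccc(C)o1 | starting material
17 | ethyl 3-(5-methylfuran-2-yl)-3-oxopropanoate | CCOC(=O)CC(=O)c1ccc(C)o1 | intermediate
18 | ethyl (3S)-3-hydroxy-3-(5-methylfuran-2-yl)propanoate | CCOC(=O)C[C@H](O)c1ccc(C)o1 | intermediate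
19 | ethyl 2-[(2S)-6-hydroxy-6-methyl-3-oxo-3,6-dihydro-2H-pyran-2-yl]acetate (anomer mixture) | CCOC(=O)C[C@@H]1OC(C)(O)C=CC1=O | intermediate
20 | ethyl 2-[(2S,6R)-6-methyl-3-oxo-3,6-dihydro-2H-pyran-2-yl]acetate | CCOC(=O)C[C@@H]1O[C@H](C)C=CC1=O | intermediate
21 | ethyl 2-[(2S,6R)-6-methyl-3-oxooxan-2-yl]acetate | CCOC(=O)C[C@@H]1O[C@H](C)CCC1=O | intermediate
22 | ethyl 2-[(2S,3S,6R)-3-hydroxy-6-methyloxan-2-yl]acetate | CCOC(=O)C[C@@H]1O[C@H](C)CC[C@@H]1O | intermediate (not isolated)
23 | (3aS,5R,7aS)-5-methylhexahydro-2H-furo[3,2-b]pyran-2-one | O=C1C[C@@H]2O[C@H](C)CC[C@@H]2O1 | intermediate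
24 | lithium enolate of 15 (lithium (3aR,7R,9aS)-7-methyl-3a,4,5,6,7,9,9a-heptahydrofuro[3,2-g]chromen-2-olate) | C[C@@H]1CCC2=C(O1)C[C@@H]3OC(O[Li])=C[C@H]3C2 | intermediate (not isolated)
25 | (3aR,7R,9aS)-3-[(3aS,5R,7aS)-2-hydroxy-5-methylhexahydro-2H-furo[3,2-b]pyran-2-yl]-7-methyl-3,3a,4,5,6,7,9,9a-octahydro-2H-furo[3,2-g]chromen-2-one (mixture at C-3 and at the hemiketal carbon) | C[C@@H]1CCC2=C(O1)C[C@@H]3OC(=O)C(C4(O)C[C@@H]5O[C@H](C)CC[C@@H]5O4)[C@H]3C2 | intermediate (not isolated)
26 | (3E,3aR,7R,9aS)-7-methyl-3-[(3aS,5R,7aS)-5-methylhexahydro-2H-furo[3,2-b]pyran-2-ylidene]-3,3a,4,5,6,7,9,9a-octahydro-2H-furo[3,2-g]chromen-2-one | C[C@@H]1CCC2=C(O1)C[C@@H]3OC(=O)/C(=C4\C[C@@H]5O[C@H](C)CC[C@@H]5O4)[C@H]3C2 | intermediate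
27 | Cordycicadin D | C[C@@H]1CCC(=O)C[C@@H]2/C(=C3/C[C@@H]4O[C@H](C)CC[C@@H]4O3)C(=O)O[C@H]2CC(=O)O1 | target

**Step count and risks**

Total step count: 14. Longest linear sequence: 8 steps (steps 1–6, 13, 14).

Steps most likely to fail:

Step 13. What may go wrong is proton transfer from lactone 23 to enolate 24 outrunning carbonyl addition, after which the enolate of 23 opens its pyran ring by β-elimination or condenses with itself. The fallback sets out from 23 and 15 and returns at 26. It changes the acyl donor to a protected open-chain Weinreb amide, whose α-protons are less acidic and whose tetrahedral adduct is held as a lithium chelate. Lactone 23 is opened with MeNH(OMe)·HCl and AlMe3 to 2-[(2S,3S,6R)-3-hydroxy-6-methyloxan-2-yl]-N-methoxy-N-methylacetamide F1. This is silylated (Et3SiCl, imidazole) to the triethylsilyl ether F2. Enolate 24, made from 15 as in step 13, is acylated by F2 to the β-keto lactone F3. PPTS in MeOH and then PPTS in toluene over 5 Å sieves remove the silyl group, close hemiketal 25 and dehydrate it to 26.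

Step 6. What may go wrong is acid-promoted β-elimination of the C-3 oxygen (as water, or as the carboxylate once the lactone has formed) through the less substituted C-1=C-2 enol ether, in competition with lactonisation. The fallback sets out from 11 and returns at 15. It changes the order of events so that C-3 carries boron, not oxygen, while the enol ether is made. Enone 11 is borylated as in step 5, but boronate 12 is isolated. CSA/MeOH and then PPTS/toluene/5 Å sieves convert 12 into the boryl hexahydrochromene ester F4. NaBO3·4H2O oxidises F4 with retention to the hydroxy ester F5; the enol ether is stable to this basic oxidant. F5 is lactonised to 15 under base catalysis (1,5,7-triazabicyclo[4.4.0]dec-5-ene, toluene, 5 Å sieves), where a homoallylic acyloxy group cannot ionise.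

Step 4. What may go wrong is slow conjugate addition to the α-branched enone, so that self-aldolisation of 8 and loss of enantiopurity of the adduct take over. The fallback sets out from 8 and returns at 11. It attaches the side chain after the ring has been closed. Aldehyde 8 is added to methyl vinyl ketone with the same amine catalyst to give methyl (3R)-3-formyl-6-oxoheptanoate F6. NaOMe/MeOH closes F6, by the same C-2–C-3 aldol condensation, to methyl 2-[(1R)-4-oxocyclohex-2-en-1-yl]acetate F7. (R)-Butane-1,3-diol is converted by selective primary tosylation into (3R)-3-hydroxybutyl 4-methylbenzenesulfonate F8, by silylation into the silyl ether tosylate F9 and by NaI in acetone into tert-butyl{[(2R)-4-iodobutan-2-yl]oxy}dimethylsilane F10. The kinetic α′-lithium enolate of F7 (LiN(iPr)2, THF, −78 °C) is alkylated with F10 in the presence of DMPU to give 11 as its epimer mixture.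

**Further compounds**

F1 | step 13 | 2-[(2S,3S,6R)-3-hydroxy-6-methyloxan-2-yl]-N-methoxy-N-methylacetamide | CON(C)C(=O)C[C@@H]1O[C@H](C)CC[C@@H]1O
F2 | step 13 | N-methoxy-N-methyl-2-[(2S,3S,6R)-6-methyl-3-[(triethylsilyl)oxy]oxan-2-yl]acetamide | CON(C)C(=O)C[C@@H]1O[C@H](C)CC[C@@H]1O[Si](CC)(CC)CC
F3 | step 13 | (3aR,7R,9aS)-7-methyl-3-{[(2S,3S,6R)-6-methyl-3-[(triethylsilyl)oxy]oxan-2-yl]acetyl}-3,3a,4,5,6,7,9,9a-octahydro-2H-furo[3,2-g]chromen-2-one (C-3 epimers) | C[C@@H]1CCC2=C(O1)C[C@@H]3OC(=O)C(C(=O)C[C@@H]4O[C@H](C)CC[C@@H]4O[Si](CC)(CC)CC)[C@H]3C2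
F4 | step 6 | methyl 2-[(2R,6R,7S)-2-methyl-7-(4,4,5,5-tetramethyl-1,3,2-dioxaborolan-2-yl)-3,4,5,6,7,8-hexahydro-2H-chromen-6-yl]acetate | COC(=O)C[C@@H]1[C@@H](B2OC(C)(C)C(C)(C)O2)CC3=C(CC[C@@H](C)O3)C1
F5 | step 6 | methyl 2-[(2R,6R,7S)-7-hydroxy-2-methyl-3,4,5,6,7,8-hexahydro-2H-chromen-6-yl]acetate | COC(=O)C[C@@H]1[C@@H](O)CC2=C(CC[C@@H](C)O2)C1
F6 | step 4 | methyl (3R)-3-formyl-6-oxoheptanoate | COC(=O)C[C@H](C=O)CCC(C)=O
F7 | step 4 | methyl 2-[(1R)-4-oxocyclohex-2-en-1-yl]acetate | COC(=O)C[C@@H]1C=CC(=O)CC1
F8 | step 4 | (3R)-3-hydroxybutyl 4-methylbenzenesulfonate | C[C@@H](O)CCOS(=O)(=O)c1ccc(C)cc1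
F9 | step 4 | (3R)-3-[(tert-butyldimethylsilyl)oxy]butyl 4-methylbenzenesulfonate | C[C@H](CCOS(=O)(=O)c1ccc(C)cc1)O[Si](C)(C)C(C)(C)C
F10 | step 4 | tert-butyl{[(2R)-4-iodobutan-2-yl]oxy}dimethylsilane | C[C@H](CCI)O[Si](C)(C)C(C)(C)C
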